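**Retrosynthetic overview**
- The strategy rests on ring B (C1'–C6'). Its C2'(OH)–C3'(prenyl)–C4'(OH) triad is the enol form of a 2-alkylcyclohexane-1,3-dione, and C1' is also the α-carbon of an acetic ester on coumarin C3.
- Key disconnection: C1'–C6' (Michael) and C2'–C3' (Dieckmann). This gives coumarin-3-acetate 8 (supplies C1', C2') and ynone 16 (supplies C3'–C6' and the prenyl chain), a four-carbon plus two-carbon anionic benzannulation.
- 8 comes from salicylaldehyde 2 by Wittig olefination–lactonisation with succinate ylide 6. 16 comes from a Johnson–Claisen ester via the Weinreb amide and an ethynyl Grignard reagent.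
- Ring order: ring A is bought, the lactone ring is closed in step 3, ring B in step 7; the 7-O-MOM group is removed last.

Key step: step 7

Assumption: the target has no stereocentre and no stereogenic double bond, so no stereocontrol is needed; ring B is numbered C1' (bonded to coumarin C3) to C6'.

Step 1
Reactants: 1 2,4-dihydroxy-6-methoxybenzaldehyde
Product: 2 2-hydroxy-6-methoxy-4-(methoxymethoxy)benzaldehyde
Conditions: MOMCl (1.05 equiv), K2CO3, acetone, 0 °C to rt
Reagents that add atoms: chloromethyl methyl ether, COCCl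
Why: Williamson-type O-alkylation (MOM ether formation) should occur at the 4-OH, which is the more acidic phenol and is not held in the hydrogen bond that ties the 2-OH to the formyl group.

Step 2
Reactants: 3 methyl (triphenylphosphoranylidene)acetate (2 equiv); 4 methyl bromoacetate
Product: 6 dimethyl 2-(triphenylphosphoranylidene)succinate, via succinylphosphonium bromide 5 (not isolated)
Conditions: EtOAc, reflux; filter off the precipitated phosphonium salt
Reagents that add atoms: none
Why: C-alkylation of the stabilised ylide gives salt 5, which the second equivalent of 3 deprotonates (transylidation), leaving ylide 6 in solution.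

Step 3
Reactants: 2 2-hydroxy-6-methoxy-4-(methoxymethoxy)benzaldehyde; 6 dimethyl 2-(triphenylphosphoranylidene)succinate
Product: 8 methyl 2-[5-methoxy-7-(methoxymethoxy)-2-oxo-2H-chromen-3-yl]acetate, via benzylidenesuccinate 7 (not isolated)
Conditions: 6 (1.3 equiv), PhNEt2, reflux (ca. 215 °C), N2
Reagents that add atoms: none
Why: Wittig olefination by the stabilised ylide is followed at this temperature by E/Z equilibration of the o-hydroxybenzylidene succinate and lactonisation of the Z-isomer onto the conjugated ester (Wittig coumarin synthesis), under neutral conditions that an aryl MOM ether tolerates.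

Step 4
Reactants: 9 2-methylbut-3-en-2-ol; 10 triethyl orthoacetate
Product: 13 ethyl 5-methylhex-4-enoate, via mixed orthoester 11 (not isolated), via ketene acetal 12 (not isolated)
Conditions: EtCO2H (cat.), neat, 140 °C, EtOH distilled off
Reagents that add atoms: none
Why: Johnson–Claisen rearrangement, in which acid-catalysed exchange and loss of ethanol give allyl ketene acetal 12 and its [3,3]-shift turns the tertiary allylic C–O bond into the C–C bond of the γ,δ-unsaturated ester with the trisubstituted alkene.

Step 5
Reactants: 13 ethyl 5-methylhex-4-enoate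
Product: 14 N-methoxy-N,5-dimethylhex-4-enamide
Conditions: MeNH(OMe)·HCl, i-PrMgCl, THF, −20 to 0 °C
Reagents that add atoms: N,O-dimethylhydroxylamine hydrochloride, CNOC.Cl
Why: Aminolysis of the ester by the chloromagnesium amide of N,O-dimethylhydroxylamine (Weinreb amide formation) is fast at low temperature and leaves the isolated alkene untouched.

Step 6
Reactants: 14 N-methoxy-N,5-dimethylhex-4-enamide
Product: 16 7-methyloct-6-en-1-yn-3-one, via magnesium hemiaminal chelate 15 (not isolated)
Conditions: HC≡CMgBr, THF, 0 °C; inverse quench into cold aq. NaHSO4; used without storage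
Reagents that add atoms: ethynylmagnesium bromide, C#C[Mg]Br
Why: Grignard addition to the Weinreb amide stops at chelate 15, so one ethynyl group is delivered and the ynone forms only on the acidic inverse quench, which also keeps the released amine protonated and unable to add to the ynone.

Step 7
Reactants: 8 methyl 2-[5-methoxy-7-(methoxymethoxy)-2-oxo-2H-chromen-3-yl]acetate; 16 7-methyloct-6-en-1-yn-3-one
Product: 19 3-[2,4-dihydroxy-3-(3-methylbut-2-en-1-yl)phenyl]-5-methoxy-7-(methoxymethoxy)-2H-chromen-2-one, via Michael adduct 17 (not isolated), via cyclohexenedione 18 (not isolated)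
Conditions: KOtBu (1.2 equiv), THF, −40 °C; 16 (1.3 equiv) added slowly, to 0 °C; then t-BuOH, 60 °C; 0.5 M HCl quench at 0 °C
Reagents that add atoms: none
Why: Proposed new method: KOtBu turns 8 into its delocalised ester enolate, which should add through the exocyclic carbon C1' (the only site that keeps the coumarin π-system intact) to the unsubstituted alkyne terminus of 16, forming C1'–C6'; adduct 17 is a vinylogous β-keto ester and rests as a pentadienyl-type anion in which the C5'–C6' bond can rotate, so the Z-enone geometry is reachable. On warming with t-BuOH as proton shuttle, a small equilibrium share of the cross-conjugated C3' enolate (C1' reprotonated) should attack the methyl ester in a 6-exo-trig Dieckmann acylation that forms C2'–C3' and, after loss of methoxide, closes ring B as 18; two enolisations then give the resorcinol irreversibly. The closest known reactions are the alkoxide-mediated Michael–Dieckmann condensation of malonates with alk-3-yn-2-ones to resorcylates and the Michael–Claisen route from enones to cyclohexane-1,3-diones; the untested element is a donor whose C1' is activated by one ester and the coumarin ring instead of two carbonyl groups. No stereocentre is created in the product, since both sp3 ring carbons of 18 become aromatic. The step needs C- over O-acylation of the ketone enolate (O-attack leads to a 2-pyranone) and closure at C3': the first should be secured thermodynamically, because the pyranone can be reopened by the methoxide its formation releases while C-acylation is locked by aromatisation, and the second by ring size, since C3' reaches the acetate carbonyl through a six-membered transition state but the lactone carbonyl only through a seven-membered one, which places the prenyl chain between the two hydroxyls.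

Step 8
Reactants: 19 3-[2,4-dihydroxy-3-(3-methylbut-2-en-1-yl)phenyl]-5-methoxy-7-(methoxymethoxy)-2H-chromen-2-one
Product: 20 3-[2,4-dihydroxy-3-(3-methylbut-2-en-1-yl)phenyl]-7-hydroxy-5-methoxy-2H-chromen-2-one
Conditions: HCl (ca. 1 M in MeOH), 0 °C to rt, stopped at full conversion
Reagents that add atoms: none
Why: Acid-catalysed methanolysis of the aryl methoxymethyl acetal (MOM deprotection), run cold and dilute so that the prenyl alkene is not protonated and the lactone stays closed.

**Compound list**
1 | 2,4-dihydroxy-6-methoxybenzaldehyde | COc1cc(O)cc(O)c1C=O | starting material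
2 | 2-hydroxy-6-methoxy-4-(methoxymethoxy)benzaldehyde | COCOc1cc(O)c(C=O)c(OC)c1 | intermediate
3 | methyl (triphenylphosphoranylidene)acetate | COC(=O)C=P(c1ccccc1)(c1ccccc1)c1ccccc1 | starting material
4 | methyl bromoacetate | COC(=O)CBr | starting material
5 | (1,4-dimethoxy-1,4-dioxobutan-2-yl)triphenylphosphonium bromide (not isolated) | COC(=O)CC(C(=O)OC)[P+](c1ccccc1)(c1ccccc1)c1ccccc1.[Br-] | intermediate
6 | dimethyl 2-(triphenylphosphoranylidene)succinate | COC(=O)CC(C(=O)OC)=P(c1ccccc1)(c1ccccc1)c1ccccc1 | intermediate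
7 | dimethyl (2Z)-2-{[2-hydroxy-6-methoxy-4-(methoxymethoxy)phenyl]methylidene}butanedioate (not isolated) | COC(=O)C/C(=C/c1c(O)cc(OCOC)cc1OC)C(=O)OC | intermediate
8 | methyl 2-[5-methoxy-7-(methoxymethoxy)-2-oxo-2H-chromen-3-yl]acetate | COCOc1cc(OC)c2cc(CC(=O)OC)c(=O)oc2c1 | intermediate
9 | 2-methylbut-3-en-2-ol | CC(C)(O)C=C | starting material
10 | triethyl orthoacetate | CCOC(C)(OCC)OCC | starting material
11 | 3-(1,1-diethoxyethoxy)-3-methylbut-1-ene (not isolated) | CCOC(C)(OCC)OC(C)(C)C=C | intermediate
12 | 3-[(1-ethoxyethenyl)oxy]-3-methylbut-1-ene (not isolated) | C=C(OCC)OC(C)(C)C=C | intermediate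
13 | ethyl 5-methylhex-4-enoate | CCOC(=O)CCC=C(C)C | intermediate
14 | N-methoxy-N,5-dimethylhex-4-enamide | CON(C)C(=O)CCC=C(C)C | intermediate
15 | bromomagnesium alkoxide of 3-[methoxy(methyl)amino]-7-methyloct-6-en-1-yn-3-ol, racemic chelated adduct (not isolated) | C#CC(O[Mg]Br)(CCC=C(C)C)N(C)OC | intermediate
16 | 7-methyloct-6-en-1-yn-3-one | C#CC(=O)CCC=C(C)C | intermediate
17 | methyl (3Z)-2-[5-methoxy-7-(methoxymethoxy)-2-oxo-2H-chromen-3-yl]-9-methyl-5-oxodeca-3,8-dienoate, racemic at C2 (not isolated) | COC(=O)C(/C=C\C(=O)CCC=C(C)C)c1cc2c(OC)cc(OCOC)cc2oc1=O | intermediate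
18 | 4-[5-methoxy-7-(methoxymethoxy)-2-oxo-2H-chromen-3-yl]-2-(3-methylbut-2-en-1-yl)cyclohex-5-ene-1,3-dione, configuration at both sp3 carbons undefined (not isolated) | COCOc1cc(OC)c2cc(C3C=CC(=O)C(CC=C(C)C)C3=O)c(=O)oc2c1 | intermediate
19 | 3-[2,4-dihydroxy-3-(3-methylbut-2-en-1-yl)phenyl]-5-methoxy-7-(methoxymethoxy)-2H-chromen-2-one | COc1cc(OCOC)cc2oc(=O)c(-c3ccc(O)c(CC=C(C)C)c3O)cc12 | intermediate
20 | 3-[2,4-dihydroxy-3-(3-methylbut-2-en-1-yl)phenyl]-7-hydroxy-5-methoxy-2H-chromen-2-one | COc1cc(O)cc2oc(=O)c(-c3ccc(O)c(CC=C(C)C)c3O)cc12 | target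

**Step count**
Total: 8 steps. Longest linear sequence: 5 steps (9 → 13 → 14 → 16 → 19 → 20; steps 4, 5, 6, 7, 8).

**Steps most likely to fail**

1. Step 7 (proposed new method). The enolate of adduct 17 may close through oxygen to a pyranone that is not funnelled back. The adduct may stall as its stabilised anion because the C3' enolate is too sparsely populated. The terminal ynone may oligomerise under base before conjugate addition.
Fallback (known chemistry, sets out from 2 and returns at 20): aldehyde 2 would be heated with ethyl bromo(triphenylphosphoranylidene)acetate in N,N-diethylaniline. Wittig olefination gives ethyl (2E)-2-bromo-3-[2-hydroxy-6-methoxy-4-(methoxymethoxy)phenyl]prop-2-enoate F1 (not isolated), which lactonises to 3-bromo-5-methoxy-7-(methoxymethoxy)-2H-chromen-2-one F2. Separately, commercial 1,3-bis(methoxymethoxy)benzene would be lithiated between the two acetal oxygens (n-BuLi, THF, 0 °C), transmetallated with CuI and alkylated with 1-bromo-3-methylbut-2-ene to give 1,3-bis(methoxymethoxy)-2-(3-methylbut-2-en-1-yl)benzene F3. A second MOM-directed ortho-lithiation (n-BuLi, TMEDA) and trapping with 2-isopropoxy-4,4,5,5-tetramethyl-1,3,2-dioxaborolane would give 2-[2,4-bis(methoxymethoxy)-3-(3-methylbut-2-en-1-yl)phenyl]-4,4,5,5-tetramethyl-1,3,2-dioxaborolane F4. Suzuki–Miyaura coupling of F2 with F4 (Pd(dppf)Cl2, K2CO3, dioxane–water, 80 °C) would give 3-[2,4-bis(methoxymethoxy)-3-(3-methylbut-2-en-1-yl)phenyl]-5-methoxy-7-(methoxymethoxy)-2H-chromen-2-one F5. Methanolic HCl would then remove the three MOM groups to give 20.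

2. Step 3. The E-olefin may lactonise onto the saturated ester and form a seven-membered ring. E/Z equilibration may be incomplete. Olefination of the electron-rich, hydrogen-bonded aldehyde may be slow.
Fallback (sets out from 2 and 4, returns at 8): commercial tert-butyl 2-(diethoxyphosphoryl)acetate would be alkylated with 4 (NaH, THF) to give 1-tert-butyl 4-methyl 2-(diethoxyphosphoryl)butanedioate F6. TFA in CH2Cl2 would free 2-(diethoxyphosphoryl)-4-methoxy-4-oxobutanoic acid F7. Esterification of the phenol of 2 with F7 (EDC, DMAP, CH2Cl2) would give 1-[2-formyl-3-methoxy-5-(methoxymethoxy)phenyl] 4-methyl 2-(diethoxyphosphoryl)butanedioate F8. DBU and LiCl in MeCN would then close the lactone ring by intramolecular Horner–Wadsworth–Emmons reaction to give 8; the tether forces the cis relation of aryl ring and lactone carbonyl, so no olefin isomerisation is needed.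

3. Step 8. Acid may promote addition of the flanking C2' or C4' hydroxyl across the prenyl alkene (chroman closure) in competition with acetal cleavage.
Fallback (sets out from 8, returns at 20): the MOM group would be removed before the prenyl chain is present. Methanolic HCl on 8 gives methyl 2-(7-hydroxy-5-methoxy-2-oxo-2H-chromen-3-yl)acetate F9. Allyl bromide and K2CO3 in acetone would give methyl 2-[5-methoxy-2-oxo-7-(prop-2-en-1-yloxy)-2H-chromen-3-yl]acetate F10; the allyl ether is introduced only after the high-temperature step 3, where it would undergo Claisen rearrangement. The annulation of step 7 with 16 would then pass through methyl (3Z)-2-[5-methoxy-2-oxo-7-(prop-2-en-1-yloxy)-2H-chromen-3-yl]-9-methyl-5-oxodeca-3,8-dienoate F11 (not isolated) and 4-[5-methoxy-2-oxo-7-(prop-2-en-1-yloxy)-2H-chromen-3-yl]-2-(3-methylbut-2-en-1-yl)cyclohex-5-ene-1,3-dione F12 (not isolated) to give 3-[2,4-dihydroxy-3-(3-methylbut-2-en-1-yl)phenyl]-5-methoxy-7-(prop-2-en-1-yloxy)-2H-chromen-2-one F13. Pd(PPh3)4 with morpholine in THF at rt (Tsuji–Trost deallylation, neutral) would give 20.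

**Further compounds**
F1 | step 7 | ethyl (2E)-2-bromo-3-[2-hydroxy-6-methoxy-4-(methoxymethoxy)phenyl]prop-2-enoate | CCOC(=O)/C(Br)=C\c1c(O)cc(OCOC)cc1OC
F2 | step 7 | 3-bromo-5-methoxy-7-(methoxymethoxy)-2H-chromen-2-one | COCOc1cc(OC)c2cc(Br)c(=O)oc2c1
F3 | step 7 | 1,3-bis(methoxymethoxy)-2-(3-methylbut-2-en-1-yl)benzene | COCOc1cccc(OCOC)c1CC=C(C)C
F4 | step 7 | 2-[2,4-bis(methoxymethoxy)-3-(3-methylbut-2-en-1-yl)phenyl]-4,4,5,5-tetramethyl-1,3,2-dioxaborolane | COCOc1ccc(B2OC(C)(C)C(C)(C)O2)c(OCOC)c1CC=C(C)C
F5 | step 7 | 3-[2,4-bis(methoxymethoxy)-3-(3-methylbut-2-en-1-yl)phenyl]-5-methoxy-7-(methoxymethoxy)-2H-chromen-2-one | COCOc1cc(OC)c2cc(-c3ccc(OCOC)c(CC=C(C)C)c3OCOC)c(=O)oc2c1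
F6 | step 3 | 1-tert-butyl 4-methyl 2-(diethoxyphosphoryl)butanedioate (racemic) | CCOP(=O)(OCC)C(CC(=O)OC)C(=O)OC(C)(C)C
F7 | step 3 | 2-(diethoxyphosphoryl)-4-methoxy-4-oxobutanoic acid (racemic) | CCOP(=O)(OCC)C(CC(=O)OC)C(=O)O
F8 | step 3 | 1-[2-formyl-3-methoxy-5-(methoxymethoxy)phenyl] 4-methyl 2-(diethoxyphosphoryl)butanedioate (racemic) | CCOP(=O)(OCC)C(CC(=O)OC)C(=O)Oc1cc(OCOC)cc(OC)c1C=O
F9 | step 8 | methyl 2-(7-hydroxy-5-methoxy-2-oxo-2H-chromen-3-yl)acetate | COc1cc(O)cc2oc(=O)c(CC(=O)OC)cc12
F10 | step 8 | methyl 2-[5-methoxy-2-oxo-7-(prop-2-en-1-yloxy)-2H-chromen-3-yl]acetate | COc1cc(OCC=C)cc2oc(=O)c(CC(=O)OC)cc12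
F11 | step 8 | methyl (3Z)-2-[5-methoxy-2-oxo-7-(prop-2-en-1-yloxy)-2H-chromen-3-yl]-9-methyl-5-oxodeca-3,8-dienoate (racemic at C2) | COC(=O)C(/C=C\C(=O)CCC=C(C)C)c1cc2c(OC)cc(OCC=C)cc2oc1=O
F12 | step 8 | 4-[5-methoxy-2-oxo-7-(prop-2-en-1-yloxy)-2H-chromen-3-yl]-2-(3-methylbut-2-en-1-yl)cyclohex-5-ene-1,3-dione | COc1cc(OCC=C)cc2oc(=O)c(C3C=CC(=O)C(CC=C(C)C)C3=O)cc12
F13 | step 8 | 3-[2,4-dihydroxy-3-(3-methylbut-2-en-1-yl)phenyl]-5-methoxy-7-(prop-2-en-1-yloxy)-2H-chromen-2-one | COc1cc(OCC=C)cc2oc(=O)c(-c3ccc(O)c(CC=C(C)C)c3O)cc12
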